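**Retrosynthetic overview**

- The strategy rests on the oxane ring (O1, C2–C6): its C2 4-hydroxy-3,5-dimethoxyphenyl group, C4 hydroxyl and C6 2-(4-hydroxy-3-methoxyphenyl)ethyl group are all cis, so all three sit equatorial on one chair. This is the pattern a chair Prins cyclisation gives.
- Cutting O1–C6, C5–C6 and C4–O gives a 3-arylpropanal (C6 and its side chain) and an S-configured aryl homoallylic alcohol (O1, C2–C5). The oxane is the only ring made, and it is made in the key step.
- The aldehyde should come from dihydroconiferyl alcohol by phenol-selective pivaloylation and oxidation. The homoallylic alcohol should come from O-pivaloyl syringaldehyde by phosphoric-acid-catalysed asymmetric allylboration.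
- Both phenols travel as pivalates, which are stable to acid and make the benzylic carbinol electron-poor. They are removed at the end together with the C4 trifluoroacetate by methanolysis.

Key step: step 5

Assumption: 4-(3-hydroxypropyl)-2-methoxyphenol (dihydroconiferyl alcohol, 1) is taken as a purchasable starting material. Ring atoms are numbered O1, C2 (carries the dimethoxyaryl group), C3, C4 (carbinol), C5, C6 (carries the arylethyl group).

**Route**

Step 1
Reactants: 1 4-(3-hydroxypropyl)-2-methoxyphenol
Product: 2 4-(3-hydroxypropyl)-2-methoxyphenyl 2,2-dimethylpropanoate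
Conditions: PivCl (1.05 equiv), NaOH (1.1 equiv), Bu4NHSO4 (cat.), CH2Cl2/H2O, 0 °C
Reagents that add atoms: pivaloyl chloride, CC(C)(C)C(=O)Cl
Why: Phase-transfer Schotten–Baumann acylation, in which aqueous NaOH deprotonates only the phenol, so the phenoxide is acylated while the neutral primary alcohol, with no acyl-transfer catalyst present, should be left alone.

Step 2
Reactants: 2 4-(3-hydroxypropyl)-2-methoxyphenyl 2,2-dimethylpropanoate
Product: 3 2-methoxy-4-(3-oxopropyl)phenyl 2,2-dimethylpropanoate
Conditions: 2,2,6,6-tetramethylpiperidin-1-oxyl (TEMPO, 10 mol %), PhI(OAc)2 (1.1 equiv), CH2Cl2, rt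
Reagents that add atoms: none
Why: Oxoammonium-mediated oxidation of a primary alcohol, which stops at the aldehyde under anhydrous conditions and should not touch the aryl ester or the acylated, deactivated arene.

Step 3
Reactants: 4 4-hydroxy-3,5-dimethoxybenzaldehyde (syringaldehyde)
Product: 5 4-formyl-2,6-dimethoxyphenyl 2,2-dimethylpropanoate
Conditions: PivCl (1.2 equiv), Et3N (1.5 equiv), 4-(dimethylamino)pyridine (10 mol %), CH2Cl2, 0 °C → rt
Reagents that add atoms: pivaloyl chloride, CC(C)(C)C(=O)Cl
Why: Nucleophile-catalysed O-acylation of a phenol, in which the acylpyridinium intermediate should overcome the hindrance of the two ortho methoxy groups.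

Step 4
Reactants: 5 4-formyl-2,6-dimethoxyphenyl 2,2-dimethylpropanoate; 6 2-allyl-4,4,5,5-tetramethyl-1,3,2-dioxaborolane (allylboronic acid pinacol ester)
Product: 8 4-[(1S)-1-hydroxybut-3-en-1-yl]-2,6-dimethoxyphenyl 2,2-dimethylpropanoate, via pinacol borate ester 7 (not isolated)
Conditions: 6 (1.2 equiv), (S)-3,3'-bis(2,4,6-triisopropylphenyl)-1,1'-binaphthalene-2,2'-diyl hydrogen phosphate (5 mol %), toluene, −30 °C; aq. NaHCO3 work-up
Reagents that add atoms: none
Why: Chiral-phosphoric-acid-catalysed allylboration of an aromatic aldehyde through a closed chair (Zimmerman–Traxler type) transition state in which the acid activates the boronate; the (S)-acid is expected to deliver the allyl group to the Si face of the formyl group and so set the S carbinol centre (the mirror image of the Re-face delivery known for the (R)-acid with aryl aldehydes; to be confirmed by Mosher ester analysis), and the aryl pivalate is inert.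

Step 5
Reactants: 8 4-[(1S)-1-hydroxybut-3-en-1-yl]-2,6-dimethoxyphenyl 2,2-dimethylpropanoate; 3 2-methoxy-4-(3-oxopropyl)phenyl 2,2-dimethylpropanoate
Product: 10 (2S,4R,6S)-2-[3,5-dimethoxy-4-(pivaloyloxy)phenyl]-6-{2-[3-methoxy-4-(pivaloyloxy)phenyl]ethyl}oxan-4-yl trifluoroacetate, via oxocarbenium trifluoroacetate 9 (not isolated)
Conditions: 3 (1.3 equiv), CF3CO2H (15 equiv), CH2Cl2, 0 °C → rt; aq. NaHCO3 work-up, crude product carried on
Reagents that add atoms: trifluoroacetic acid, OC(=O)C(F)(F)F
Why: Trifluoroacetic acid condenses alcohol 8 with aldehyde 3 to the (E)-oxocarbenium ion 9; the terminal alkene carbon attacks the aldehyde-derived carbon in a cation–olefin cyclisation and trifluoroacetate captures the developing secondary cation at C4, so O1–C6, C5–C6 and C4–O are made in one operation. The closest known reaction type is the trifluoroacetic-acid-mediated Prins cyclisation of homoallylic alcohols with aliphatic aldehydes to all-cis 2,6-disubstituted oxan-4-yl trifluoroacetates. The oxane ring closes in a 6-endo-trig mode through a chair transition state. The C6 centre is controlled by the existing C2 carbinol centre, because the C2 aryl group sits equatorial and the (E)-ion places the arylethyl group equatorial as well, so C6 forms cis to C2; the C4 centre is controlled by equatorial capture of the chair cation by trifluoroacetate. The step needs all-cis diastereoselectivity and retention of the enantiopurity of 8: the first follows from the chair with three equatorial groups, and the second should be secured by the aryl ring of 8, whose para pivaloyloxy group and two meta methoxy groups make the benzylic carbon electron-poor and so disfavour benzylic ionisation and 2-oxonia-Cope exchange.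

Step 6
Reactants: 10 (2S,4R,6S)-2-[3,5-dimethoxy-4-(pivaloyloxy)phenyl]-6-{2-[3-methoxy-4-(pivaloyloxy)phenyl]ethyl}oxan-4-yl trifluoroacetate
Product: 12 (2S,4R,6S)-2-(4-hydroxy-3,5-dimethoxyphenyl)-6-[2-(4-hydroxy-3-methoxyphenyl)ethyl]oxan-4-ol, via oxan-4-ol bis-pivalate 11 (not isolated)
Conditions: NaOMe (4 equiv), degassed MeOH, rt → 40 °C, under argon; AcOH quench
Reagents that add atoms: none
Why: Methoxide-mediated transesterification (Zemplén type), in which the trifluoroacetate should go first and the two aryl pivalates follow because their phenoxide leaving groups make them far more labile than alkyl pivalates; no stereocentre is touched and the benzylic C2–O1 ether should be stable to methoxide at this temperature.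

**Compound list**

1 | 4-(3-hydroxypropyl)-2-methoxyphenol (dihydroconiferyl alcohol) | COc1cc(CCCO)ccc1O | starting material
2 | 4-(3-hydroxypropyl)-2-methoxyphenyl 2,2-dimethylpropanoate | COc1cc(CCCO)ccc1OC(=O)C(C)(C)C | intermediate
3 | 2-methoxy-4-(3-oxopropyl)phenyl 2,2-dimethylpropanoate | O=CCCc1ccc(OC(=O)C(C)(C)C)c(OC)c1 | intermediate
4 | 4-hydroxy-3,5-dimethoxybenzaldehyde (syringaldehyde) | COc1cc(C=O)cc(OC)c1O | starting material
5 | 4-formyl-2,6-dimethoxyphenyl 2,2-dimethylpropanoate | COc1cc(C=O)cc(OC)c1OC(=O)C(C)(C)C | intermediate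
6 | 2-allyl-4,4,5,5-tetramethyl-1,3,2-dioxaborolane (allylboronic acid pinacol ester) | C=CCB1OC(C)(C)C(C)(C)O1 | starting material
7 | 2,6-dimethoxy-4-{(1S)-1-[(4,4,5,5-tetramethyl-1,3,2-dioxaborolan-2-yl)oxy]but-3-en-1-yl}phenyl 2,2-dimethylpropanoate | C=CC[C@@H](c1cc(OC)c(OC(=O)C(C)(C)C)c(OC)c1)OB1OC(C)(C)C(C)(C)O1 | intermediate (not isolated)
8 | 4-[(1S)-1-hydroxybut-3-en-1-yl]-2,6-dimethoxyphenyl 2,2-dimethylpropanoate | C=CC[C@@H](c1cc(OC)c(OC(=O)C(C)(C)C)c(OC)c1)O | intermediate
9 | (E)-oxocarbenium trifluoroacetate formed from 8 and 3 (O-alkylidene oxonium ion, S at the benzylic carbon) | C=CC[C@@H](c1cc(OC)c(OC(=O)C(C)(C)C)c(OC)c1)/[O+]=C/CCc1ccc(OC(=O)C(C)(C)C)c(OC)c1.[O-]C(=O)C(F)(F)F | intermediate (not isolated)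
10 | (2S,4R,6S)-2-[3,5-dimethoxy-4-(pivaloyloxy)phenyl]-6-{2-[3-methoxy-4-(pivaloyloxy)phenyl]ethyl}oxan-4-yl trifluoroacetate | COc1cc(CC[C@H]2C[C@@H](OC(=O)C(F)(F)F)C[C@@H](c3cc(OC)c(OC(=O)C(C)(C)C)c(OC)c3)O2)ccc1OC(=O)C(C)(C)C | intermediate
11 | (2S,4R,6S)-2-[3,5-dimethoxy-4-(pivaloyloxy)phenyl]-6-{2-[3-methoxy-4-(pivaloyloxy)phenyl]ethyl}oxan-4-ol | COc1cc(CC[C@H]2C[C@@H](O)C[C@@H](c3cc(OC)c(OC(=O)C(C)(C)C)c(OC)c3)O2)ccc1OC(=O)C(C)(C)C | intermediate (not isolated)
12 | (2S,4R,6S)-2-(4-hydroxy-3,5-dimethoxyphenyl)-6-[2-(4-hydroxy-3-methoxyphenyl)ethyl]oxan-4-ol | COc1cc(CC[C@H]2C[C@@H](O)C[C@@H](c3cc(OC)c(O)c(OC)c3)O2)ccc1O | target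

**Step count and risks**

Total step count: 6. Longest linear sequence: 4 steps (steps 3, 4, 5 and 6 from syringaldehyde; the branch through steps 1 and 2 is equally long).

Steps most likely to fail:

1. Step 5 (Prins cyclisation). What may go wrong is fragment exchange: the first oxocarbenium ion rearranges by 2-oxonia-Cope shift to its aryl-conjugated isomer, which is hydrolysed and recombines to symmetric 2,6-disubstituted oxanes. Benzylic ionisation of the carbinol before ring closure could also erode enantiopurity. The fallback exchanges the roles of the two partners; it sets out from aldehyde 3 (using 6 and 5) and comes back to the route at 10. Aldehyde 3 would be allylborated with 6 under the conditions of step 4 but with the (R)-antipode of the phosphoric acid. Through the pinacol borate ester 2-methoxy-4-{(3S)-3-[(4,4,5,5-tetramethyl-1,3,2-dioxaborolan-2-yl)oxy]hex-5-en-1-yl}phenyl 2,2-dimethylpropanoate F1, this should give the non-benzylic homoallylic alcohol 4-[(3S)-3-hydroxyhex-5-en-1-yl]-2-methoxyphenyl 2,2-dimethylpropanoate F2. Alcohol F2 and aromatic aldehyde 5 in CF3CO2H/CH2Cl2 should then pass through the aryl-conjugated (E)-oxocarbenium trifluoroacetate F3 and close through the same chair to trifluoroacetate 10. In this version the stereocentre sits on a carbon that cannot ionise, and the first-formed ion is already the more stable member of the oxonia-Cope pair, so there is no thermodynamic drive towards exchange.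

2. Step 4 (asymmetric allylboration). What may go wrong is insufficient enantioselectivity, or induction in the sense opposite to the one assumed for this catalyst antipode. The fallback replaces catalytic induction by resolution; it sets out from aldehyde 5 and comes back at 8. Aldehyde 5 would be allylated without stereocontrol under Barbier conditions (allyl bromide, Zn dust, THF/sat. aq. NH4Cl, rt) to racemic 4-(1-hydroxybut-3-en-1-yl)-2,6-dimethoxyphenyl 2,2-dimethylpropanoate F4. Lipase-mediated transesterification (Burkholderia cepacia lipase, vinyl acetate, t-BuOMe, 30 °C) should then acylate the R enantiomer to 4-[(1R)-1-acetoxybut-3-en-1-yl]-2,6-dimethoxyphenyl 2,2-dimethylpropanoate F5 and leave the S alcohol 8, which is separated by chromatography. The allylzinc reagent and the lipase should both spare the hindered aryl pivalate.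

3. Step 6 (global deprotection). What may go wrong is incomplete methanolysis of the pivalate on the dimethoxyaryl ring, which is shielded by two ortho methoxy groups, and air oxidation of the electron-rich phenoxides on long exposure to base. The fallback cleaves the esters by hydride instead of alkoxide; it sets out from 10 and arrives directly at 12. Treatment of 10 with diisobutylaluminium hydride (i-Bu2AlH, excess) in CH2Cl2 at −78 → 0 °C, followed by aqueous potassium sodium tartrate work-up, should reduce the trifluoroacetate and both pivalates, and the phenols would be held as aluminium phenoxides until the quench.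

**Further compounds**

F1 | step 5 | 2-methoxy-4-{(3S)-3-[(4,4,5,5-tetramethyl-1,3,2-dioxaborolan-2-yl)oxy]hex-5-en-1-yl}phenyl 2,2-dimethylpropanoate | COc1cc(CC[C@H](OB2OC(C)(C)C(C)(C)O2)CC=C)ccc1OC(=O)C(C)(C)C
F2 | step 5 | 4-[(3S)-3-hydroxyhex-5-en-1-yl]-2-methoxyphenyl 2,2-dimethylpropanoate | COc1cc(CC[C@H](O)CC=C)ccc1OC(=O)C(C)(C)C
F3 | step 5 | (E)-oxocarbenium trifluoroacetate formed from F2 and 5 (aryl-conjugated O-alkylidene oxonium ion, S at the alkyl carbinol carbon) | COc1cc(CC[C@H](/[O+]=C/c2cc(OC)c(OC(=O)C(C)(C)C)c(OC)c2)CC=C)ccc1OC(=O)C(C)(C)C.[O-]C(=O)C(F)(F)F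
F4 | step 4 | racemic 4-(1-hydroxybut-3-en-1-yl)-2,6-dimethoxyphenyl 2,2-dimethylpropanoate | C=CCC(O)c1cc(OC)c(OC(=O)C(C)(C)C)c(OC)c1
F5 | step 4 | 4-[(1R)-1-acetoxybut-3-en-1-yl]-2,6-dimethoxyphenyl 2,2-dimethylpropanoate | C=CC[C@H](c1cc(OC)c(OC(=O)C(C)(C)C)c(OC)c1)OC(C)=O
F0 | step 6 | none | none
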